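**Retrosynthetic overview**
1. Feature: in ring C the ester oxygen on C3 sits next to the C4 ketone and trans to the phenyl on C2. The target is therefore an α-acyloxy ketone whose acyl group can be handed over from the neighbouring oxygen O4.
2. Last disconnection: the two O–Si bonds at O5 and O7 of ring A, cleaved with buffered fluoride.
3. Key disconnection: the C3–O and O3–acyl bonds, leading back to the C3=C4 enol ester that carries the (S)-2-methylbutanoyl group on O4. Oxidation occurs anti to the C2 phenyl, and the acyl group then shifts from O4 to O3 with retention at C3.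
4. Enol ester: the O4–acyl bond, leading back to the C4 lithium enolate of bis-silylated (2S)-pinocembrin and the symmetric anhydride of (S)-2-methylbutanoic acid.
5. No ring is formed. Rings A, B and C and the C2 centre come with (2S)-pinocembrin, the side-chain centre comes with the acid, and only C3 is created.

Key step: step 4

Assumption: (2S)-pinocembrin 1 is bought as the enantiopure levorotatory natural product, and its enantiopurity is checked by chiral HPLC before use, because racemic material is also sold.

**Step 1**
Reactants: 1 (2S)-pinocembrin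
Product: 2 (2S)-5,7-bis(tert-butyldimethylsilyloxy)-2-phenylchroman-4-one
Conditions: TBSOTf (2.3 equiv), 2,6-lutidine (3.5 equiv), CH2Cl2, −20 → 0 °C; neutral work-up, Et3N-deactivated silica
Reagents that add atoms: tert-butyldimethylsilyl triflate, CC(C)(C)[Si](C)(C)OS(=O)(=O)C(F)(F)F
Why: Phenol silylation with a silyl triflate, whose high electrophilicity should overcome the 5-OH···O=C4 hydrogen bond, while the weak, hindered base cannot enolise C3, so the retro-oxa-Michael channel that would scramble C2 stays closed.

**Step 2**
Reactants: 3 (S)-2-methylbutanoic acid (2 equiv)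
Product: 5 (2S)-2-methylbutanoic anhydride, via O-acylisourea 4 (not isolated)
Conditions: DCC (0.5 equiv per acid), CH2Cl2, 0 °C → rt; filter, concentrate
Reagents that add atoms: none
Why: Carbodiimide dehydration in which a second acid molecule acylates on O-acylisourea 4; no amine base and no acyl halide are present, so neither a ketene nor an enol pathway can erode the α-stereocentre.

**Step 3**
Reactants: 2 (2S)-5,7-bis(tert-butyldimethylsilyloxy)-2-phenylchroman-4-one; 5 (2S)-2-methylbutanoic anhydride
Product: 7 (2S)-5,7-bis(tert-butyldimethylsilyloxy)-2-phenyl-2H-chromen-4-yl (2S)-2-methylbutanoate, via lithium enolate 6 (not isolated)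
Conditions: LiN(SiMe3)2 (0.98 equiv), THF, −78 °C, 20 min; cannulate into 5 (2.5 equiv), THF, −78 → −40 °C; pH 7 buffer; work-up and storage in the dark, below 0 °C
Reagents that add atoms: none
Why: Kinetic deprotonation at C3 (the only enolisable site) followed by O-acylation of the lithium enolate through inverse addition into excess hard acyl donor; at −78 °C the lithium enolate should neither expel the O1 phenoxide nor accept the peri silyl group, so C2 is kept, and the slight deficit of base spares the stereocentre of the anhydride.

**Step 4**
Reactants: 7 (2S)-5,7-bis(tert-butyldimethylsilyloxy)-2-phenyl-2H-chromen-4-yl (2S)-2-methylbutanoate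
Product: 9 (2R,3R)-5,7-bis(tert-butyldimethylsilyloxy)-4-oxo-2-phenylchroman-3-yl (2S)-2-methylbutanoate, via acyloxy epoxide 8 (not isolated)
Conditions: DMDO (1.2 equiv, dried acetone solution), CH2Cl2, 4 Å MS, −40 → 0 °C, dark; volatiles off at 0 °C; then anhydrous p-TsOH (10 mol %), CH2Cl2, 0 °C, same flask; pH 7 buffer
Reagents that add atoms: dimethyldioxirane, CC1(C)OO1
Why: DMDO transfers one oxygen atom in a concerted step to C3=C4, the most nucleophilic π bond of 7 because it is an enol ester conjugated with O1 and the 5,7-dioxygenated ring A, and this gives acyloxy epoxide 8. The sulfonic acid protonates the oxirane oxygen and the C4–O bond ionises, since the C4 cation is carried by the acyloxy oxygen, by O1 and by the silyloxy groups ortho and para to C4a; the freed C3 hydroxyl then adds to the activated acyl carbon through a five-membered cyclic array, the acyl group passes from O4 to O3, and O4 becomes the ketone oxygen. The closest known reaction type is enol ester epoxidation followed by acid-induced rearrangement of the acyloxy epoxide to an α-acyloxy ketone, where strong acid gives retention and a concerted thermal or weak-acid shift gives inversion. No ring of the product is closed; the oxirane is a transient three-membered ring made by syn addition and opened again in the same flask. The one new stereocentre, C3, is set by substrate control: the C2 phenyl of the half-chair 2H-chromene shields its own face, oxygen arrives on the other face, and because that oxygen never leaves C3 the 2,3-trans (2R,3R) arrangement results. The step needs chemoselectivity for the alkene over the arenes (a near-stoichiometric neutral oxidant at low temperature), facial selectivity (the C2 phenyl), and C4–O rather than C3–O cleavage (cation stabilisation at C4, dry strong acid, and the fact that the invertive path would force the acyloxy group onto the phenyl-bearing face).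

**Step 5**
Reactants: 9 (2R,3R)-5,7-bis(tert-butyldimethylsilyloxy)-4-oxo-2-phenylchroman-3-yl (2S)-2-methylbutanoate
Product: 10 (2R,3R)-5,7-dihydroxy-4-oxo-2-phenylchroman-3-yl (2S)-2-methylbutanoate
Conditions: Bu4NF/AcOH (1:1, 2.5 equiv each), THF, 0 °C
Reagents that add atoms: none
Why: Fluoride-induced cleavage of aryl silyl ethers driven by Si–F bond formation; acetic acid protonates each phenoxide at once, so the medium should never become basic enough to enolise C3, open ring C, or move or cleave the ester.

**Compound list**
1 | (2S)-pinocembrin, (2S)-5,7-dihydroxy-2-phenylchroman-4-one | O=C1C[C@@H](c2ccccc2)Oc2cc(O)cc(O)c12 | starting material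
2 | (2S)-5,7-bis(tert-butyldimethylsilyloxy)-2-phenylchroman-4-one | O=C1C[C@@H](c2ccccc2)Oc2cc(O[Si](C)(C)C(C)(C)C)cc(O[Si](C)(C)C(C)(C)C)c12 | intermediate
3 | (S)-2-methylbutanoic acid | CC[C@H](C)C(=O)O | starting material
4 | N,N'-dicyclohexyl-O-[(2S)-2-methylbutanoyl]isourea (not isolated) | CC[C@H](C)C(=O)OC(=NC1CCCCC1)NC1CCCCC1 | intermediate
5 | (2S)-2-methylbutanoic anhydride, both centres S | CC[C@H](C)C(=O)OC(=O)[C@@H](C)CC | intermediate
6 | lithium (2S)-5,7-bis(tert-butyldimethylsilyloxy)-2-phenyl-2H-chromen-4-olate (not isolated) | [Li+].[O-]C1=C[C@@H](c2ccccc2)Oc2cc(O[Si](C)(C)C(C)(C)C)cc(O[Si](C)(C)C(C)(C)C)c12 | intermediate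
7 | (2S)-5,7-bis(tert-butyldimethylsilyloxy)-2-phenyl-2H-chromen-4-yl (2S)-2-methylbutanoate | CC[C@H](C)C(=O)OC1=C[C@@H](c2ccccc2)Oc2cc(O[Si](C)(C)C(C)(C)C)cc(O[Si](C)(C)C(C)(C)C)c12 | intermediate
8 | (2R,3R,4R)-3,4-epoxy-5,7-bis(tert-butyldimethylsilyloxy)-2-phenylchroman-4-yl (2S)-2-methylbutanoate, oxirane oxygen anti to the C2 phenyl (not isolated) | CC[C@H](C)C(=O)O[C@@]12O[C@@H]1[C@@H](c1ccccc1)Oc1cc(O[Si](C)(C)C(C)(C)C)cc(O[Si](C)(C)C(C)(C)C)c12 | intermediate
9 | (2R,3R)-5,7-bis(tert-butyldimethylsilyloxy)-4-oxo-2-phenylchroman-3-yl (2S)-2-methylbutanoate | CC[C@H](C)C(=O)O[C@H]1C(=O)c2c(O[Si](C)(C)C(C)(C)C)cc(O[Si](C)(C)C(C)(C)C)cc2O[C@@H]1c1ccccc1 | intermediate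
10 | (2R,3R)-5,7-dihydroxy-4-oxo-2-phenylchroman-3-yl (2S)-2-methylbutanoate (CNP0276295.2) | CC[C@H](C)C(=O)O[C@H]1C(=O)c2c(O)cc(O)cc2O[C@@H]1c1ccccc1 | target

Total step count: 5
Longest linear sequence: 4 (steps 1, 3, 4, 5; step 2 is a side branch)

**Steps most likely to fail**

**Step 4.**
- What may go wrong:
  - incomplete discrimination between the two faces of the C3=C4 bond;
  - leakage into the invertive acyl shift;
  - capture of the C4 cation by adventitious water with loss of the acyl group;
  - over-oxidation of ring A.
  - Partial loss of the peri silyl group under the acid is harmless, since it is removed in step 5.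
- Fallback: the C3–O bond is made on the enolate instead of on the enol ester. It sets out from 2.
  - Lithium enolate 6, made as in step 3, is oxidised at −78 °C with DMDO. This enolate hydroxylation is known on flavanones to deliver the 2,3-trans ketol, here (2R,3R)-5,7-bis-O-TBS-pinobanksin F1.
  - The trans ketol is also the thermodynamically preferred diequatorial isomer.
  - F1 is esterified with anhydride 5 (DMAP cat., pyridine, CH2Cl2, 0 °C), and the route is rejoined at 9.

**Step 3.**
- What may go wrong:
  - expulsion of the O1 phenoxide from the enolate, which opens ring C and erodes C2;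
  - migration of the peri silyl group from O5 to O4;
  - acylation at C3 instead of O4;
  - enolisation of the anhydride by residual base;
  - light-induced electrocyclic opening of the 2H-chromene on handling.
- Fallback: no stoichiometric enolate is ever accumulated. It sets out from 2.
  - Soft enolisation (Me3SiOTf, Et3N, CH2Cl2, 0 °C) silylates the carbonyl oxygen before the C3 proton is lost. It gives the trimethylsilyl enol ether F2.
  - Acid 3 is converted with cyanuric fluoride and pyridine into (S)-2-methylbutanoyl fluoride F3.
  - F2 and F3 are combined in THF at −78 °C with a catalytic amount of Bu4N[Ph3SiF2]. This is the known fluoride-catalysed O-acylation of silyl enol ethers by acyl fluorides.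
  - In that chain process the enolate is released only in the presence of the acyl donor, and each acylation returns fluoride. The unhindered Me3Si–O bond should be attacked far faster than the aryl TBS ethers.
  - The route is rejoined at 7.

**Step 1.**
- What may go wrong:
  - slow silylation of the hydrogen-bonded 5-OH;
  - competing silylation of the C4 enol;
  - hydrolytic loss of the peri silyl ether on work-up or chromatography.
- Fallback: the phenols are masked with the same acyl group that the target carries. It sets out from 1.
  - Both phenols are esterified with anhydride 5 (pyridine, DMAP cat., CH2Cl2, 0 °C → rt). Under such conditions chelated 5-OH groups of flavanones are routinely acylated without ring opening. The product is bis-ester F4.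
  - LiN(SiMe3)2 in THF at −78 °C gives lithium enolate F5, and a quench into excess 5 gives the tris-acyl enol ester F6.
  - A shift of the peri acyl group from O5 to O4 is harmless here, because all acyl groups are identical and the freed phenoxide is acylated again.
  - A Baker–Venkataraman-type C-acylation is barred because C3 points away from C5 in the fused ring.
  - DMDO and then p-TsOH, as in step 4, give the tris-ester F8 by way of acyloxy epoxide F7.
  - The two aryl esters are active esters of an acidic phenol. They are removed by imidazole-catalysed methanolysis (imidazole, MeOH, rt) in preference to the hindered secondary C3 ester.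
  - The route is rejoined at 10.

**Further compounds**
F1 | step 4 | (2R,3R)-5,7-bis(tert-butyldimethylsilyloxy)-3-hydroxy-2-phenylchroman-4-one | O[C@H]1C(=O)c2c(O[Si](C)(C)C(C)(C)C)cc(O[Si](C)(C)C(C)(C)C)cc2O[C@@H]1c1ccccc1
F2 | step 3 | (2S)-5,7-bis(tert-butyldimethylsilyloxy)-2-phenyl-4-(trimethylsilyloxy)-2H-chromene | C[Si](C)(C)OC1=C[C@@H](c2ccccc2)Oc2cc(O[Si](C)(C)C(C)(C)C)cc(O[Si](C)(C)C(C)(C)C)c12
F3 | step 3 | (S)-2-methylbutanoyl fluoride | CC[C@H](C)C(=O)F
F4 | step 1 | (2S)-4-oxo-2-phenylchromane-5,7-diyl bis[(2S)-2-methylbutanoate] | O=C1C[C@@H](c2ccccc2)Oc2cc(OC(=O)[C@@H](C)CC)cc(OC(=O)[C@@H](C)CC)c12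
F5 | step 1 | lithium enolate of F4 (not isolated) | [Li+].[O-]C1=C[C@@H](c2ccccc2)Oc2cc(OC(=O)[C@@H](C)CC)cc(OC(=O)[C@@H](C)CC)c12
F6 | step 1 | (2S)-2-phenyl-2H-chromene-4,5,7-triyl tris[(2S)-2-methylbutanoate] | CC[C@H](C)C(=O)OC1=C[C@@H](c2ccccc2)Oc2cc(OC(=O)[C@@H](C)CC)cc(OC(=O)[C@@H](C)CC)c12
F7 | step 1 | (2R,3R,4R)-3,4-epoxy-2-phenylchromane-4,5,7-triyl tris[(2S)-2-methylbutanoate], oxirane oxygen anti to the phenyl (not isolated) | CC[C@H](C)C(=O)O[C@@]12O[C@@H]1[C@@H](c1ccccc1)Oc1cc(OC(=O)[C@@H](C)CC)cc(OC(=O)[C@@H](C)CC)c12
F8 | step 1 | (2R,3R)-4-oxo-2-phenylchromane-3,5,7-triyl tris[(2S)-2-methylbutanoate] | CC[C@H](C)C(=O)O[C@H]1C(=O)c2c(OC(=O)[C@@H](C)CC)cc(OC(=O)[C@@H](C)CC)cc2O[C@@H]1c1ccccc1
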